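## Retrosynthetic overview

1. Feature: ring A (C6–C7=C8–C10–C12–C13) is a cyclohexenecarboxylic acid. C8 carries C9O2H and is bonded to the methyl-bearing C10–H, and spiro C13 lies two bonds beyond C10. Read with C12=C13 as the alkene and an oxygen on C7, this γ,δ-unsaturated acid is the [3,3] product of a δ-lactone (ring O on C13) that carries an (E)-propenyl group on C13.
2. Last disconnection: ring C and the 11-membered carbocycle together, by a chain-tethered Diels–Alder reaction (bonds C16–C17 and C20–C21). The partners are the spiro α-methylbutenolide and a 1,2-bis(silyloxy)diene built on C19. The adduct is unmasked to the C17/C18 diketone.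
3. Spiro γ-lactone (O14–C13): iodolactonisation of the C12=C13 alkene left by the rearrangement, carried out before the C7 oxygen is eliminated to the C7=C8 enoate.
4. Ring A: lactone-to-cyclohexene Ireland–Claisen rearrangement (C8–C10). The lactone comes from an Evans syn aldol (C6, C7), a Weinreb ketone synthesis, a chelate-controlled (E)-propenyl addition (C13) and an oxidative lactonisation. The chain comes from desymmetrised meso-2,4-dimethylglutaric anhydride (C2, C22).
5. Ring order: sacrificial δ-lactone, then ring A, then spiro γ-lactone (later butenolide), then ring C and the macrocycle in one step.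

Key step: step 18

Labels: positions follow the target SMILES. C2 and C22 are the CHMe carbons of the chain, C3–C5 and C24 its CH2 groups. Ring A is C6, C7=C8(C9O2H), C10(Me), C12H2 and spiro C13. The lactone is O14–C15(=O)–C16(Me)–C21. Ring C is completed by C17(=O), C18(=O), C19H and C20H2.

Assumption 1: (DHQD)2AQN is taken to open the carbonyl that leads to 2; if the antipodal hemiester forms, (DHQ)2AQN is used and nothing else changes.

Assumption 2: the target is taken to rest as the C17/C18 diketone drawn, with C19–H in the cis-1,3-bridged orientation that enolisation can reach.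

Remark on C7: the syn aldol gives (7R), so O7 is trans to the C6 chain on the lactone. The centre is erased in step 24. Until then it supports the chelate of step 15, keeps the chain and O7 staggered in the boat of step 18, and sits equatorial in the chair of step 22.

Remark on order: the C7=C8 enoate is unveiled only after C13 is sp3. A 1,4-cyclohexadiene with a doubly allylic, vinylogously acidic C6–H would risk epimerisation and aromatisation.

## Route

Step 1
Reactants: 1 meso-2,4-dimethylglutaric anhydride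
Product: 2 (2R,4S)-5-methoxy-2,4-dimethyl-5-oxopentanoic acid
Conditions: MeOH, (DHQD)2AQN (cat.), Et2O, −40 °C
Reagents that add atoms: methanol (CO)
Why: Cinchona-alkaloid-catalysed desymmetrising alcoholysis of a meso anhydride, in which the catalyst picks one enantiotopic carbonyl so that both syn methyl centres (C2, C22) become defined at once.

Step 2
Reactants: 2 (2R,4S)-5-methoxy-2,4-dimethyl-5-oxopentanoic acid
Product: 4 (3S,5R)-3,5-dimethyltetrahydro-2H-pyran-2-one, via hydroxy ester 3 (not isolated)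
Conditions: BH3·SMe2, THF, 0 °C to rt; aq. work-up; TsOH (cat.), CH2Cl2, rt
Reagents that add atoms: none
Why: Borane reduces the free acid chemoselectively beside the ester and acid-catalysed lactonisation closes the six-membered ring without touching a stereocentre.

Step 3
Reactants: 4 (3S,5R)-3,5-dimethyltetrahydro-2H-pyran-2-one
Product: 5 (3S,5R)-3,5-dimethyltetrahydro-2H-pyran-2-ol (lactol, anomers)
Conditions: DIBAL-H (1.05 equiv), CH2Cl2, −78 °C
Reagents that add atoms: none
Why: Partial reduction of a lactone, which stops at the stable aluminium hemiacetal at low temperature.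

Step 4
Reactants: 5 lactol; 6 (3-carboxypropyl)triphenylphosphonium bromide
Product: 8 (4Z,6S,8R)-9-hydroxy-6,8-dimethylnon-4-enoic acid, via carboxylate ylide 7 (not isolated)
Conditions: 6, NaHMDS, THF, 0 °C; then 5, −78 °C to rt; HCl work-up
Reagents that add atoms: none
Why: Wittig olefination of the open hydroxy-aldehyde form of a lactol with a non-stabilised carboxylate ylide adds C4–C6 and C13 in one step, and the (Z) geometry is removed in step 5.

Step 5
Reactants: 8 (4Z,6S,8R)-9-hydroxy-6,8-dimethylnon-4-enoic acid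
Product: 9 (6R,8R)-9-hydroxy-6,8-dimethylnonanoic acid
Conditions: H2 (1 atm), Pd/C, EtOAc, rt
Reagents that add atoms: none
Why: Catalytic hydrogenation of an unhindered disubstituted alkene, with no hydrogenolysable group present.

Step 6
Reactants: 9 (6R,8R)-9-hydroxy-6,8-dimethylnonanoic acid
Product: 11 (6R,8R)-9-(TBDPS-oxy)-6,8-dimethylnonanoic acid, via silyl ester 10 (not isolated)
Conditions: TBDPSCl (2.2 equiv), imidazole, DMF, rt; then K2CO3 (cat.), MeOH–H2O, rt
Reagents that add atoms: tert-butyl(chloro)diphenylsilane (CC(C)(C)[Si](Cl)(c1ccccc1)c1ccccc1)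
Why: Silylation of alcohol and acid followed by selective hydrolysis of the much more labile silyl ester leaves the robust C19 silyl ether.

Step 7
Reactants: 11 (6R,8R)-9-(TBDPS-oxy)-6,8-dimethylnonanoic acid; 12 (S)-4-benzyl-1,3-oxazolidin-2-one
Product: 14 (S)-4-benzyl-3-[(6R,8R)-9-(TBDPS-oxy)-6,8-dimethylnonanoyl]oxazolidin-2-one, via mixed pivalic anhydride 13 (not isolated)
Conditions: PivCl, Et3N, THF, −20 °C; then 12, LiCl, rt
Reagents that add atoms: none
Why: N-acylation of the oxazolidinone through the mixed anhydride, which is attacked at the less hindered carbonyl.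

Step 8
Reactants: 15 propane-1,3-diol
Product: 16 3-(TBS-oxy)propan-1-ol
Conditions: NaH (1 equiv), THF, rt; TBSCl
Reagents that add atoms: tert-butyl(chloro)dimethylsilane (CC(C)(C)[Si](C)(C)Cl)
Why: Monosilylation of a symmetrical diol through its sparingly soluble monosodium alkoxide.

Step 9
Reactants: 16 3-(TBS-oxy)propan-1-ol
Product: 17 3-(TBS-oxy)propanal
Conditions: TEMPO (cat.), PhI(OAc)2, CH2Cl2, rt
Reagents that add atoms: none
Why: Oxoammonium-catalysed oxidation of a primary alcohol, which stops at the aldehyde in the absence of water.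

Step 10
Reactants: 14 N-acyl oxazolidinone; 17 3-(TBS-oxy)propanal
Product: 19 syn-aldol adduct (C6 S and C7 R), via (Z)-dibutylboron enolate 18 (not isolated)
Conditions: Bu2BOTf, Et3N, CH2Cl2, −78 to 0 °C; 17, −78 to 0 °C; H2O2, MeOH, pH 7 buffer
Reagents that add atoms: none
Why: Evans syn aldol reaction, in which the (Z)-boron enolate reacts through a chair transition state on the face opposite the benzyl group and sets C6 (S) and C7 (R).

Step 11
Reactants: 19 syn-aldol adduct
Product: 20 Weinreb amide (C6 S and C7 R, free C7–OH)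
Conditions: MeONHMe·HCl, AlMe3, THF, −10 to 0 °C
Reagents that add atoms: N,O-dimethylhydroxylamine hydrochloride (CNOC.Cl)
Why: Aluminium-amide transamidation of the imide, assisted by the free β-hydroxyl, releases the auxiliary without epimerisation.

Step 12
Reactants: 15 propane-1,3-diol
Product: 21 3-(PMB-oxy)propan-1-ol
Conditions: NaH (1 equiv), PMBCl, Bu4NI (cat.), THF, 0 °C to rt
Reagents that add atoms: 4-methoxybenzyl chloride (COc1ccc(CCl)cc1)
Why: Williamson mono-etherification of the symmetrical diol.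

Step 13
Reactants: 21 3-(PMB-oxy)propan-1-ol
Product: 22 1-[(3-bromopropoxy)methyl]-4-methoxybenzene
Conditions: CBr4, PPh3, CH2Cl2, 0 °C
Reagents that add atoms: carbon tetrabromide (BrC(Br)(Br)Br)
Why: Appel bromination of a primary alcohol under neutral conditions that spare the PMB ether.

Step 14
Reactants: 20 Weinreb amide; 22 1-[(3-bromopropoxy)methyl]-4-methoxybenzene
Product: 24 β-hydroxy ketone (C13 ketone bearing the C21–C15 chain), via 3-(PMB-oxy)propylmagnesium bromide 23 (not isolated)
Conditions: 22, Mg, THF; then 20, 0 °C (excess 23)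
Reagents that add atoms: none
Why: Weinreb ketone synthesis, in which the first equivalent deprotonates C7–OH and the chelated tetrahedral adduct survives until work-up, so neither over-addition nor C6 epimerisation should occur.

Step 15
Reactants: 24 β-hydroxy ketone; 25 (E)-1-bromoprop-1-ene
Product: 28 tertiary allylic alcohol (C13 R; free C7–OH), via (E)-propenyllithium 26 (not isolated), via (E)-propenylmagnesium bromide 27 (not isolated)
Conditions: 25, t-BuLi (2 equiv), Et2O, −78 °C; MgBr2·OEt2; then 24, CH2Cl2–Et2O, −78 to −20 °C (excess 27)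
Reagents that add atoms: none
Why: Chelation-controlled (Cram 1,3-chelate) Grignard addition, in which the O7 magnesium alkoxide binds the ketone, the syn-aldol array puts C8 equatorial and the C6 chain axial on the six-membered chelate, and the propenyl group, kept (E) by retentive Br–Li–Mg exchange, adds axially anti to that chain to set C13.

Step 16
Reactants: 28 tertiary allylic alcohol
Product: 29 triol (C9, C7 and C13 hydroxyls free)
Conditions: HF·pyridine, pyridine, THF, 0 °C
Reagents that add atoms: none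
Why: Buffered fluoride cleaves the primary TBS ether much faster than the TBDPS ether and is too weakly acidic to ionise the tertiary allylic alcohol.

Step 17
Reactants: 29 triol
Product: 31 δ-lactone (4R,5S,6R)-4-hydroxy-6-[(E)-prop-1-enyl]-6-[3-(PMB-oxy)propyl]-5-[(4R,6R)-7-(TBDPS-oxy)-4,6-dimethylheptyl]tetrahydropyran-2-one, via lactol 30 (not isolated)
Conditions: TEMPO (cat.), PhI(OAc)2, CH2Cl2, rt
Reagents that add atoms: none
Why: Oxidative lactonisation of a 1,3,5-triol, in which the oxoammonium salt takes only the primary alcohol, the aldehyde closes on the C13 hydroxyl to the six-membered lactol and a second oxidation gives the β-hydroxy-δ-lactone.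

Step 18
Reactants: 31 δ-lactone
Product: 35 ring-A acid (1S,2S,3R,6S)-2-hydroxy-6-methyl-4-[3-(PMB-oxy)propyl]-3-[(4R,6R)-7-(TBDPS-oxy)-4,6-dimethylheptyl]cyclohex-4-ene-1-carboxylic acid, via dilithio alkoxide-enolate 32 (not isolated), via bis(trimethylsilyl) ketene acetal 33 (not isolated), via trimethylsilyl ester 34 (not isolated)
Conditions: LDA (3 equiv), THF, −78 to −40 °C; TMSCl–Et3N, −78 °C to rt; PhMe, 100 °C; then aq. citric acid, THF, rt
Reagents that add atoms: none
Why: Two equivalents of LDA convert 31 into alkoxide-enolate 32, in which the C7 oxygen is an oxide and cannot leave (as in Fráter–Seebach dianions), and silylation on both oxygens gives ketene acetal 33; on heating, 33 undergoes a concerted suprafacial [3,3] shift in which C8 bonds to C10, the C13–O bond breaks and the C12=C13 alkene and silyl ester 34 appear, and mild acid then frees the acid and the C7 hydroxyl. The closest known reaction type is the Ireland–Claisen rearrangement of lactone silyl ketene acetals that carry an alkenyl group on the carbinol carbon, which is established for six-membered lactones and 6-alkenyl-1,4-dioxan-2-ones giving six-membered rings. Ring A (C8–C7–C6–C13–C12–C10) closes in the sigmatropic event itself: because the C6–C7 bridge ties C13 to C8, the pericyclic array can only be a boat (bicyclo[2.2.2]octane-like) and the new ring alkene is necessarily cis. C10 is controlled by C13, since the bond forms on the allyl face from which the oxygen departs with the methyl of the (E)-propenyl group outside, which places the C10 methyl cis to the C6 chain; C8 is controlled by the boat topology (C9 cis to the C10 methyl) and is erased in step 24. The step needs O- rather than C-silylation, no β-elimination, and rearrangement before ionisation of the tertiary allylic C–O bond; the oxide at C7, the amine-buffered neutral medium and the fully substituted C13, which weakens the breaking bond, secure this. Only the propenyl group offers an allyl terminus (the C21 chain is saturated), and the chain and O7 are trans on the C6–C7 bridge, so they do not eclipse in the boat and only O7 faces H–C10.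

Step 19
Reactants: 35 ring-A acid
Product: 36 2-(trimethylsilyl)ethyl (TMSE) ester of 35
Conditions: TMSCH2CH2OH, DCC, DMAP (cat.), CH2Cl2, 0 °C to rt
Reagents that add atoms: 2-(trimethylsilyl)ethanol (C[Si](C)(C)CCO)
Why: Steglich esterification with a primary alcohol outruns acylation of the hindered C7 hydroxyl, which is trans to C9 and cannot form a β-lactone, and gives an ester that tolerates base, Lewis acid and heat.

Step 20
Reactants: 36 TMSE ester
Product: 37 C15 primary alcohol (diol with C7–OH)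
Conditions: DDQ, CH2Cl2–pH 7 buffer, 0 °C
Reagents that add atoms: none
Why: Oxidative cleavage of the PMB ether by hydride abstraction and hydrolysis, orthogonal to both silicon groups and the alkene.

Step 21
Reactants: 37 C15 primary alcohol
Product: 39 C15 carboxylic acid (γ,δ-unsaturated through C13=C12), via aldehyde 38 (not isolated)
Conditions: TEMPO (cat.), PhI(OAc)2, MeCN–H2O, rt
Reagents that add atoms: water (O)
Why: Oxoammonium oxidation in water carries the primary alcohol through the aldehyde hydrate to the acid, while the hindered secondary C7 hydroxyl reacts much more slowly.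

Step 22
Reactants: 39 C15 carboxylic acid
Product: 40 spiro iodolactone (O14 on C13 cis to C6 chain and C10 methyl; C12–I trans to O14)
Conditions: I2, NaHCO3, MeCN, 0 °C, dark
Reagents that add atoms: iodine (II)
Why: 5-exo iodolactonisation, in which iodonium forms on the face anti to the two allylic substituents and the carboxylate opens it at tertiary C13 in trans-diaxial fashion through the chair that keeps the C6 chain, O7 and C9 equatorial, setting C13 (R in the target).

Step 23
Reactants: 40 spiro iodolactone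
Product: 41 spiro γ-lactone (C12H2)
Conditions: Bu3SnH, AIBN (cat.), PhH, 80 °C
Reagents that add atoms: none
Why: Radical chain dehalogenation, in which hydrogen transfer to the C12 radical is far faster than acyloxy migration and no stereocentre is affected.

Step 24
Reactants: 41 spiro γ-lactone
Product: 43 C7=C8 enoate spirolactone, via mesylate 42 (not isolated)
Conditions: MsCl, Et3N, CH2Cl2, 0 °C; then DBU, PhMe, 70 °C
Reagents that add atoms: none
Why: Mesylation and E1cB elimination through the ester α-position (C8–H), the only open pathway because no C–H is antiperiplanar to O7 in either chair, gives only the conjugated alkene and erases C7 and C8.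

Step 25
Reactants: 43 C7=C8 enoate spirolactone
Product: 44 α-methyl spirolactone (C16 epimers)
Conditions: LDA (1.1 equiv), THF, −78 °C; MeI
Reagents that add atoms: iodomethane (CI)
Why: Kinetic deprotonation takes the unhindered, more acidic lactone C16H2 rather than the hindered tertiary γ-C6–H of the enoate, and enolate alkylation installs the C16 methyl, whose configuration is irrelevant.

Step 26
Reactants: 44 α-methyl spirolactone
Product: 47 spiro α-methylbutenolide (C16=C21), via α-phenylselanyl lactone 45 (not isolated), via selenoxide 46 (not isolated)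
Conditions: LDA, THF, −78 °C; PhSeBr; then H2O2, pyridine, CH2Cl2, 0 °C to rt
Reagents that add atoms: none
Why: α-Selenenylation and selenoxide syn-elimination, in which a syn C21–H is available in the five-membered ring so that the conjugated endocyclic alkene should prevail, as in the standard route to α-alkylbutenolides.

Step 27
Reactants: 47 spiro α-methylbutenolide
Product: 48 C19 primary alcohol
Conditions: HF·pyridine, THF, rt
Reagents that add atoms: none
Why: Acidic fluoride removes the TBDPS ether but does not attack the tetraalkylsilane of the TMSE ester.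

Step 28
Reactants: 48 C19 primary alcohol
Product: 49 C19 aldehyde
Conditions: Dess–Martin periodinane, CH2Cl2, rt
Reagents that add atoms: none
Why: Dess–Martin oxidation is neutral and should not epimerise the α-centre C22.

Step 29
Reactants: 49 C19 aldehyde
Product: 50 terminal alkyne (C19≡C20H)
Conditions: dimethyl (1-diazo-2-oxopropyl)phosphonate, K2CO3, MeOH, 0 °C to rt
Reagents that add atoms: dimethyl (1-diazo-2-oxopropyl)phosphonate (CC(=O)C(=[N+]=[N-])P(=O)(OC)OC)
Why: Ohira–Bestmann (Seyferth–Gilbert) homologation adds C20 under mild carbonate conditions that hindered esters, the butenolide and α-methyl aldehydes tolerate.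

Step 30
Reactants: 50 terminal alkyne
Product: 52 2-iodo-1-alkene (C19(I)=C20H2), via 2-iodoalkenyl-9-BBN 51 (not isolated)
Conditions: B-iodo-9-BBN, pentane–CH2Cl2, −20 to 0 °C; then AcOH
Reagents that add atoms: B-iodo-9-borabicyclo[3.3.1]nonane (IB1C2CCCC1CCC2)
Why: Syn-haloboration of a terminal alkyne puts boron on the terminal and iodine on the internal carbon, alkenes do not react, and protodeboronation gives the Markovnikov vinyl iodide.

Step 31
Reactants: 52 2-iodo-1-alkene; 53 (TBS-oxy)acetaldehyde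
Product: 54 allylic alcohol (C18 epimers; C17H2OTBS)
Conditions: 53, CrCl2, NiCl2 (cat.), DMF, rt
Reagents that add atoms: none
Why: Nozaki–Hiyama–Kishi coupling joins C19 to C18 chemoselectively at the aldehyde in the presence of the ester, enoate and butenolide.

Step 32
Reactants: 54 allylic alcohol
Product: 55 α-methylene ketone (C18=O)
Conditions: Dess–Martin periodinane, CH2Cl2, rt
Reagents that add atoms: none
Why: Dess–Martin oxidation of the allylic alcohol removes the C18 centre and gives the cross-conjugated enone under neutral conditions.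

Step 33
Reactants: 55 α-methylene ketone
Product: 56 (Z)-1,2-bis(TBS-oxy)-3-alkylbuta-1,3-diene
Conditions: TBSOTf, Et3N, CH2Cl2, −78 to 0 °C
Reagents that add atoms: tert-butyldimethylsilyl trifluoromethanesulfonate (CC(C)(C)[Si](C)(C)OS(=O)(=O)C(F)(F)F)
Why: Soft enolisation can occur only toward C17 and should give the enol ether with the C17 oxygen trans to C19 (less allylic strain), that is, the outside position of the s-cis diene; the butenolide has no γ-H and cannot be silylated.

Step 34
Reactants: 56 bis(silyloxy)diene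
Product: 57 tetracyclic Diels–Alder adduct (C16 and C21 as in the target; C17 unassigned; C18=C19 silyl enol ether)
Conditions: PhMe (1 mM), BHT (cat.), sealed vessel, 160 °C
Reagents that add atoms: none
Why: Proposed new method: a type-2 intramolecular Diels–Alder reaction in which the diene is tied through its inner carbon C19 by eight atoms to C21 of a trisubstituted α-methylbutenolide has not been shown; the reasoning is that the C17 silyloxy and C19 alkyl groups place the largest HOMO coefficient on C20, which matches the electrophilic β-carbon C21 (C17 then closes on C16), that the tether reaches only the butenolide face syn to C6 so that suprafacial addition sets C21 and C16 with a cis ring fusion, that the C18=C19 bridgehead enol ether of a bicyclo[8.3.1] frame is unstrained, and that the syn-1,3-dimethyl chain disfavours extended conformers; the closest known reaction types are macrocycle-forming intramolecular Diels–Alder reactions (11- to 14-membered rings) onto five-membered unsaturated lactam or tetronate dienophiles, type-2 intramolecular Diels–Alder reactions giving bicyclo[n.3.1] bridgehead alkenes, and intermolecular additions of silyloxydienes to butenolides; C17 is an inconsequential centre.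

Step 35
Reactants: 57 Diels–Alder adduct
Product: 58 acyloin acid (C17–OH, C18=O, C19–H as in the target, free C9O2H)
Conditions: TBAF, AcOH, THF, 0 °C to rt
Reagents that add atoms: none
Why: Buffered fluoride cleaves the enol ether, the C17 silyl ether and the TMSE ester (with loss of ethene) together, and protonation at C19 with equilibration α to the ketone should give the cis-1,3-bridged isomer, the only one the 11-membered ring accommodates without an inward bridgehead.

Step 36
Reactants: 58 acyloin acid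
Product: 59 CNP0115928.1 (target)
Conditions: Dess–Martin periodinane, CH2Cl2, rt
Reagents that add atoms: none
Why: Dess–Martin oxidation of an α-hydroxy ketone gives the 1,2-diketone without C–C cleavage, tolerates the free acid and removes the unassigned C17 centre.

## Compound list

1 | meso-2,4-dimethylglutaric anhydride | C[C@@H]1C[C@H](C)C(=O)OC1=O | starting material
2 | (2R,4S)-5-methoxy-2,4-dimethyl-5-oxopentanoic acid | COC(=O)[C@@H](C)C[C@@H](C)C(=O)O | intermediate
3 | methyl (2S,4R)-5-hydroxy-2,4-dimethylpentanoate | COC(=O)[C@@H](C)C[C@@H](C)CO | intermediate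
4 | (3S,5R)-3,5-dimethyltetrahydro-2H-pyran-2-one | O=C1[C@@H](C)C[C@@H](C)CO1 | intermediate
5 | (3S,5R)-3,5-dimethyltetrahydro-2H-pyran-2-ol | OC1[C@@H](C)C[C@@H](C)CO1 | intermediate
6 | (3-carboxypropyl)triphenylphosphonium bromide | OC(=O)CCC[P+](c1ccccc1)(c1ccccc1)c1ccccc1.[Br-] | starting material
7 | sodium 4-(triphenylphosphoranylidene)butanoate | [Na+].[O-]C(=O)CCC=P(c1ccccc1)(c1ccccc1)c1ccccc1 | intermediate
8 | (4Z,6S,8R)-9-hydroxy-6,8-dimethylnon-4-enoic acid | OC(=O)CC/C=C\[C@@H](C)C[C@@H](C)CO | intermediate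
9 | (6R,8R)-9-hydroxy-6,8-dimethylnonanoic acid | OC(=O)CCCC[C@@H](C)C[C@@H](C)CO | intermediate
10 | TBDPS ester of 11 | CC(C)(C)[Si](c1ccccc1)(c1ccccc1)OC(=O)CCCC[C@@H](C)C[C@@H](C)CO[Si](c1ccccc1)(c1ccccc1)C(C)(C)C | intermediate
11 | (6R,8R)-9-(TBDPS-oxy)-6,8-dimethylnonanoic acid | OC(=O)CCCC[C@@H](C)C[C@@H](C)CO[Si](c1ccccc1)(c1ccccc1)C(C)(C)C | intermediate
12 | (S)-4-benzyl-1,3-oxazolidin-2-one | O=C1N[C@@H](Cc2ccccc2)CO1 | starting material
13 | mixed pivalic anhydride of 11 | CC(C)(C)C(=O)OC(=O)CCCC[C@@H](C)C[C@@H](C)CO[Si](c1ccccc1)(c1ccccc1)C(C)(C)C | intermediate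
14 | (S)-4-benzyl-3-[(6R,8R)-9-(TBDPS-oxy)-6,8-dimethylnonanoyl]oxazolidin-2-one | O=C1OC[C@H](Cc2ccccc2)N1C(=O)CCCC[C@@H](C)C[C@@H](C)CO[Si](c2ccccc2)(c2ccccc2)C(C)(C)C | intermediate
15 | propane-1,3-diol | OCCCO | starting material
16 | 3-(TBS-oxy)propan-1-ol | OCCCO[Si](C)(C)C(C)(C)C | intermediate
17 | 3-(TBS-oxy)propanal | O=CCCO[Si](C)(C)C(C)(C)C | intermediate
18 | (Z)-dibutylboron enolate of 14 | CCCCB(CCCC)O/C(=C\CCC[C@@H](C)C[C@@H](C)CO[Si](c1ccccc1)(c1ccccc1)C(C)(C)C)N1C(=O)OC[C@@H]1Cc1ccccc1 | intermediate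
19 | syn-aldol adduct (C6 S, C7 R) | O=C1OC[C@H](Cc2ccccc2)N1C(=O)[C@@H](CCC[C@@H](C)C[C@@H](C)CO[Si](c2ccccc2)(c2ccccc2)C(C)(C)C)[C@H](O)CCO[Si](C)(C)C(C)(C)C | intermediate
20 | Weinreb amide (C6 S, C7 R) | CON(C)C(=O)[C@@H](CCC[C@@H](C)C[C@@H](C)CO[Si](c1ccccc1)(c1ccccc1)C(C)(C)C)[C@H](O)CCO[Si](C)(C)C(C)(C)C | intermediate
21 | 3-(PMB-oxy)propan-1-ol | OCCCOCc1ccc(OC)cc1 | intermediate
22 | 1-[(3-bromopropoxy)methyl]-4-methoxybenzene | BrCCCOCc1ccc(OC)cc1 | intermediate
23 | 3-(PMB-oxy)propylmagnesium bromide | Br[Mg]CCCOCc1ccc(OC)cc1 | intermediate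
24 | β-hydroxy ketone (C13=O) | COc1ccc(COCCCC(=O)[C@@H](CCC[C@@H](C)C[C@@H](C)CO[Si](c2ccccc2)(c2ccccc2)C(C)(C)C)[C@H](O)CCO[Si](C)(C)C(C)(C)C)cc1 | intermediate
25 | (E)-1-bromoprop-1-ene | C/C=C/Br | starting material
26 | (E)-prop-1-enyllithium | C/C=C/[Li] | intermediate
27 | (E)-prop-1-enylmagnesium bromide | C/C=C/[Mg]Br | intermediate
28 | tertiary allylic alcohol (C13 R, C6 S, C7 R; C9–OTBS) | C/C=C/[C@](O)(CCCOCc1ccc(OC)cc1)[C@@H](CCC[C@@H](C)C[C@@H](C)CO[Si](c1ccccc1)(c1ccccc1)C(C)(C)C)[C@H](O)CCO[Si](C)(C)C(C)(C)C | intermediate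
29 | triol | C/C=C/[C@](O)(CCCOCc1ccc(OC)cc1)[C@@H](CCC[C@@H](C)C[C@@H](C)CO[Si](c1ccccc1)(c1ccccc1)C(C)(C)C)[C@H](O)CCO | intermediate
30 | six-membered lactol of the C9 aldehyde | OC1C[C@@H](O)[C@H](CCC[C@@H](C)C[C@@H](C)CO[Si](c2ccccc2)(c2ccccc2)C(C)(C)C)[C@](/C=C/C)(CCCOCc2ccc(OC)cc2)O1 | intermediate
31 | δ-lactone, Claisen precursor (4R,5S,6R) | O=C1C[C@@H](O)[C@H](CCC[C@@H](C)C[C@@H](C)CO[Si](c2ccccc2)(c2ccccc2)C(C)(C)C)[C@](/C=C/C)(CCCOCc2ccc(OC)cc2)O1 | intermediate
32 | dilithio alkoxide-enolate of 31 | [Li]OC1=C[C@@H](O[Li])[C@H](CCC[C@@H](C)C[C@@H](C)CO[Si](c2ccccc2)(c2ccccc2)C(C)(C)C)[C@](/C=C/C)(CCCOCc2ccc(OC)cc2)O1 | intermediate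
33 | bis(trimethylsilyl) ketene acetal | C[Si](C)(C)OC1=C[C@@H](O[Si](C)(C)C)[C@H](CCC[C@@H](C)C[C@@H](C)CO[Si](c2ccccc2)(c2ccccc2)C(C)(C)C)[C@](/C=C/C)(CCCOCc2ccc(OC)cc2)O1 | intermediate
34 | trimethylsilyl ester (C7–OTMS) of 35 | C[Si](C)(C)OC(=O)[C@@H]1[C@@H](O[Si](C)(C)C)[C@H](CCC[C@@H](C)C[C@@H](C)CO[Si](c2ccccc2)(c2ccccc2)C(C)(C)C)C(CCCOCc2ccc(OC)cc2)=C[C@@H]1C | intermediate
35 | ring-A cyclohexene acid, Claisen product (1S,2S,3R,6S) | OC(=O)[C@@H]1[C@@H](O)[C@H](CCC[C@@H](C)C[C@@H](C)CO[Si](c2ccccc2)(c2ccccc2)C(C)(C)C)C(CCCOCc2ccc(OC)cc2)=C[C@@H]1C | intermediate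
36 | TMSE ester of 35 | C[Si](C)(C)CCOC(=O)[C@@H]1[C@@H](O)[C@H](CCC[C@@H](C)C[C@@H](C)CO[Si](c2ccccc2)(c2ccccc2)C(C)(C)C)C(CCCOCc2ccc(OC)cc2)=C[C@@H]1C | intermediate
37 | C15 alcohol | C[Si](C)(C)CCOC(=O)[C@@H]1[C@@H](O)[C@H](CCC[C@@H](C)C[C@@H](C)CO[Si](c2ccccc2)(c2ccccc2)C(C)(C)C)C(CCCO)=C[C@@H]1C | intermediate
38 | C15 aldehyde | C[Si](C)(C)CCOC(=O)[C@@H]1[C@@H](O)[C@H](CCC[C@@H](C)C[C@@H](C)CO[Si](c2ccccc2)(c2ccccc2)C(C)(C)C)C(CCC=O)=C[C@@H]1C | intermediate
39 | C15 carboxylic acid | C[Si](C)(C)CCOC(=O)[C@@H]1[C@@H](O)[C@H](CCC[C@@H](C)C[C@@H](C)CO[Si](c2ccccc2)(c2ccccc2)C(C)(C)C)C(CCC(=O)O)=C[C@@H]1C | intermediate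
40 | spiro iodolactone | C[Si](C)(C)CCOC(=O)[C@@H]1[C@@H](O)[C@H](CCC[C@@H](C)C[C@@H](C)CO[Si](c2ccccc2)(c2ccccc2)C(C)(C)C)[C@@]2(CCC(=O)O2)[C@@H](I)[C@@H]1C | intermediate
41 | spiro γ-lactone (C7–OH) | C[Si](C)(C)CCOC(=O)[C@@H]1[C@@H](O)[C@H](CCC[C@@H](C)C[C@@H](C)CO[Si](c2ccccc2)(c2ccccc2)C(C)(C)C)[C@@]2(CCC(=O)O2)C[C@@H]1C | intermediate
42 | C7 mesylate | C[Si](C)(C)CCOC(=O)[C@@H]1[C@@H](OS(C)(=O)=O)[C@H](CCC[C@@H](C)C[C@@H](C)CO[Si](c2ccccc2)(c2ccccc2)C(C)(C)C)[C@@]2(CCC(=O)O2)C[C@@H]1C | intermediate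
43 | C7=C8 enoate spirolactone | C[Si](C)(C)CCOC(=O)C1=C[C@H](CCC[C@@H](C)C[C@@H](C)CO[Si](c2ccccc2)(c2ccccc2)C(C)(C)C)[C@@]2(CCC(=O)O2)C[C@@H]1C | intermediate
44 | α-methyl spirolactone (C16 epimers) | C[Si](C)(C)CCOC(=O)C1=C[C@H](CCC[C@@H](C)C[C@@H](C)CO[Si](c2ccccc2)(c2ccccc2)C(C)(C)C)[C@@]2(CC(C)C(=O)O2)C[C@@H]1C | intermediate
45 | α-methyl-α-phenylselanyl lactone | C[Si](C)(C)CCOC(=O)C1=C[C@H](CCC[C@@H](C)C[C@@H](C)CO[Si](c2ccccc2)(c2ccccc2)C(C)(C)C)[C@@]2(CC(C)([Se]c3ccccc3)C(=O)O2)C[C@@H]1C | intermediate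
46 | selenoxide of 45 | C[Si](C)(C)CCOC(=O)C1=C[C@H](CCC[C@@H](C)C[C@@H](C)CO[Si](c2ccccc2)(c2ccccc2)C(C)(C)C)[C@@]2(CC(C)([Se](=O)c3ccccc3)C(=O)O2)C[C@@H]1C | intermediate
47 | spiro α-methylbutenolide (C19–OTBDPS) | C[Si](C)(C)CCOC(=O)C1=C[C@H](CCC[C@@H](C)C[C@@H](C)CO[Si](c2ccccc2)(c2ccccc2)C(C)(C)C)[C@@]2(C=C(C)C(=O)O2)C[C@@H]1C | intermediate
48 | C19 alcohol | C[Si](C)(C)CCOC(=O)C1=C[C@H](CCC[C@@H](C)C[C@@H](C)CO)[C@@]2(C=C(C)C(=O)O2)C[C@@H]1C | intermediate
49 | C19 aldehyde | C[Si](C)(C)CCOC(=O)C1=C[C@H](CCC[C@@H](C)C[C@@H](C)C=O)[C@@]2(C=C(C)C(=O)O2)C[C@@H]1C | intermediate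
50 | terminal alkyne | C[Si](C)(C)CCOC(=O)C1=C[C@H](CCC[C@@H](C)C[C@@H](C)C#C)[C@@]2(C=C(C)C(=O)O2)C[C@@H]1C | intermediate
51 | (Z)-2-iodoalkenyl-9-BBN | C[Si](C)(C)CCOC(=O)C1=C[C@H](CCC[C@@H](C)C[C@@H](C)/C(I)=C/B3C4CCCC3CCC4)[C@@]2(C=C(C)C(=O)O2)C[C@@H]1C | intermediate
52 | 2-iodo-1-alkene | C[Si](C)(C)CCOC(=O)C1=C[C@H](CCC[C@@H](C)C[C@@H](C)C(I)=C)[C@@]2(C=C(C)C(=O)O2)C[C@@H]1C | intermediate
53 | (TBS-oxy)acetaldehyde | O=CCO[Si](C)(C)C(C)(C)C | starting material
54 | allylic alcohol (C18 epimers) | C[Si](C)(C)CCOC(=O)C1=C[C@H](CCC[C@@H](C)C[C@@H](C)C(=C)C(O)CO[Si](C)(C)C(C)(C)C)[C@@]2(C=C(C)C(=O)O2)C[C@@H]1C | intermediate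
55 | α-methylene ketone | C[Si](C)(C)CCOC(=O)C1=C[C@H](CCC[C@@H](C)C[C@@H](C)C(=C)C(=O)CO[Si](C)(C)C(C)(C)C)[C@@]2(C=C(C)C(=O)O2)C[C@@H]1C | intermediate
56 | (Z)-1,2-bis(TBS-oxy)diene | C[Si](C)(C)CCOC(=O)C1=C[C@H](CCC[C@@H](C)C[C@@H](C)C(=C)/C(O[Si](C)(C)C(C)(C)C)=C/O[Si](C)(C)C(C)(C)C)[C@@]2(C=C(C)C(=O)O2)C[C@@H]1C | intermediate
57 | tetracyclic Diels–Alder adduct (C17 unassigned) | C[C@@H]1CCC[C@H]2C=C(C(=O)OCC[Si](C)(C)C)[C@@H](C)C[C@@]23OC(=O)[C@@]2(C)C(O[Si](C)(C)C(C)(C)C)C(O[Si](C)(C)C(C)(C)C)=C(C[C@H]23)[C@H](C)C1 | intermediate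
58 | acyloin acid (C17 unassigned) | C[C@@H]1CCC[C@H]2C=C(C(=O)O)[C@@H](C)C[C@@]23OC(=O)[C@@]2(C)C(O)C(=O)[C@H](C[C@H]23)[C@H](C)C1 | intermediate
59 | CNP0115928.1 | C[C@@H]1CCC[C@H]2C=C(C(=O)O)[C@@H](C)C[C@@]23OC(=O)[C@@]2(C)C(=O)C(=O)[C@H](C[C@H]23)[C@H](C)C1 | target

## Step count and risks

Total step count: 36. Longest linear sequence: 32 steps (1–7, 10, 11, 14–36).

**Step 34 (tethered Diels–Alder reaction).**
- The cycloaddition may be too slow. The trisubstituted butenolide is a poor 2π partner and an 11-membered closure has a low effective molarity.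
- Thermal loss of the silyl dienol ether, oligomerisation, or closure in the para-bridged sense could then take over.
- Fallback: it sets out from 56 and comes back at 58, and it makes the two bonds one at a time by known polar reactions.
- Catalytic triflimide under silyl-transfer conditions (CH2Cl2, high dilution, −78 to −20 °C) should trigger a vinylogous Mukaiyama–Michael addition of C20 to C21. The C17–O silyl group moves to the lactone oxygen, giving the 11-membered silyl ketene acetal–enal F1.
- BF3·OEt2 at −78 °C then closes C16–C17 as a six-membered intramolecular Mukaiyama aldol reaction to the hydroxy enol ether F2.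
- The conditions of step 35 convert F2 into 58.

**Step 18 (lactone Ireland–Claisen rearrangement).**
- Incomplete dianion formation could open β-elimination. C-silylation could compete. The tertiary allylic C–O bond could ionise before the strained boat is reached.
- Fallback: it sets out from 24 and comes back at 35. Ring A is closed by metathesis instead of by the sigmatropic step, and C10 is set by an open-chain Ireland–Claisen rearrangement.
- TBSOTf/2,6-lutidine gives the silyl ether F3. Ph3P=CH2 gives the 1,1-disubstituted alkene F4. HF·pyridine at 0 °C gives the primary alcohol F5. TEMPO/PhI(OAc)2/H2O gives the acid F6.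
- DCC/DMAP with (R,E)-pent-3-en-2-ol gives the allylic ester F7.
- LDA/TMSCl in THF–DMPU and warming should give the diene acid F8 through a chair transition state with 1,3-chirality transfer.
- A second-generation Grubbs catalyst closes C12=C13 with loss of propene to the silyl-protected ring-A acid F9. HF·pyridine then frees the C7 hydroxyl to give 35.
- A C8 epimer formed on this path would converge at 43.

**Step 15 (chelate-controlled propenyl addition).**
- If the magnesium chelate is not maintained, facial selectivity at C13 drops. Enolisation or retro-aldol cleavage of the β-oxido ketone can also consume material.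
- Fallback: it sets out from 20 and comes back at 29. The order of the two C–C bond formations at C13 is reversed, so that Felkin–Anh control replaces chelation.
- TESOTf/2,6-lutidine gives the silyl-protected amide F10, and (E)-propenyllithium 26 gives the enone F11.
- The organocerium reagent from 23 and CeCl3 should add 1,2 and anti to the large C7 branch, giving the tertiary alcohol F12.
- HF·pyridine removes the TES ether and the primary TBS ether together to give 29.

Further compounds
F1 | step 34 | 11-membered silyl ketene acetal–enal (C20–C21 formed) | C[C@@H]1CCC[C@H]2C=C(C(=O)OCC[Si](C)(C)C)[C@@H](C)C[C@@]23OC(O[Si](C)(C)C(C)(C)C)=C(C)[C@H]3C/C(=C(/O[Si](C)(C)C(C)(C)C)C=O)[C@H](C)C1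
F2 | step 34 | hydroxy enol ether (C17–OH, C18–OTBS) | C[C@@H]1CCC[C@H]2C=C(C(=O)OCC[Si](C)(C)C)[C@@H](C)C[C@@]23OC(=O)[C@@]2(C)C(O)C(O[Si](C)(C)C(C)(C)C)=C(C[C@H]23)[C@H](C)C1
F3 | step 18 | C7–OTBS ketone | COc1ccc(COCCCC(=O)[C@@H](CCC[C@@H](C)C[C@@H](C)CO[Si](c2ccccc2)(c2ccccc2)C(C)(C)C)[C@H](O[Si](C)(C)C(C)(C)C)CCO[Si](C)(C)C(C)(C)C)cc1
F4 | step 18 | 1,1-disubstituted alkene (C13=CH2) | COc1ccc(COCCCC(=C)[C@@H](CCC[C@@H](C)C[C@@H](C)CO[Si](c2ccccc2)(c2ccccc2)C(C)(C)C)[C@H](O[Si](C)(C)C(C)(C)C)CCO[Si](C)(C)C(C)(C)C)cc1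
F5 | step 18 | C9 primary alcohol | COc1ccc(COCCCC(=C)[C@@H](CCC[C@@H](C)C[C@@H](C)CO[Si](c2ccccc2)(c2ccccc2)C(C)(C)C)[C@H](O[Si](C)(C)C(C)(C)C)CCO)cc1
F6 | step 18 | C9 carboxylic acid | COc1ccc(COCCCC(=C)[C@@H](CCC[C@@H](C)C[C@@H](C)CO[Si](c2ccccc2)(c2ccccc2)C(C)(C)C)[C@H](O[Si](C)(C)C(C)(C)C)CC(=O)O)cc1
F7 | step 18 | (R,E)-pent-3-en-2-yl ester | COc1ccc(COCCCC(=C)[C@@H](CCC[C@@H](C)C[C@@H](C)CO[Si](c2ccccc2)(c2ccccc2)C(C)(C)C)[C@H](O[Si](C)(C)C(C)(C)C)CC(=O)O[C@H](C)/C=C/C)cc1
F8 | step 18 | open-chain Claisen diene acid | OC(=O)[C@@H]([C@@H](C)/C=C/C)[C@@H](O[Si](C)(C)C(C)(C)C)[C@H](CCC[C@@H](C)C[C@@H](C)CO[Si](c1ccccc1)(c1ccccc1)C(C)(C)C)C(=C)CCCOCc1ccc(OC)cc1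
F9 | step 18 | C7–OTBS ring-A acid | OC(=O)[C@@H]1[C@@H](O[Si](C)(C)C(C)(C)C)[C@H](CCC[C@@H](C)C[C@@H](C)CO[Si](c2ccccc2)(c2ccccc2)C(C)(C)C)C(CCCOCc2ccc(OC)cc2)=C[C@@H]1C
F10 | step 15 | C7–OTES Weinreb amide | CON(C)C(=O)[C@@H](CCC[C@@H](C)C[C@@H](C)CO[Si](c1ccccc1)(c1ccccc1)C(C)(C)C)[C@H](O[Si](CC)(CC)CC)CCO[Si](C)(C)C(C)(C)C
F11 | step 15 | (E)-propenyl ketone | C/C=C/C(=O)[C@@H](CCC[C@@H](C)C[C@@H](C)CO[Si](c1ccccc1)(c1ccccc1)C(C)(C)C)[C@H](O[Si](CC)(CC)CC)CCO[Si](C)(C)C(C)(C)C
F12 | step 15 | tertiary alcohol (C7–OTES) | C/C=C/[C@](O)(CCCOCc1ccc(OC)cc1)[C@@H](CCC[C@@H](C)C[C@@H](C)CO[Si](c1ccccc1)(c1ccccc1)C(C)(C)C)[C@H](O[Si](CC)(CC)CC)CCO[Si](C)(C)C(C)(C)C
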